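## Structural features

The target is a 2-aryl-2,3-dihydro-1-benzofuran. Benzene ring A is fused to the dihydrofuran through C3a and C7a. C2 carries a 4-hydroxy-3-methoxyphenyl (guaiacyl) ring, C3 carries a one-carbon arm (C9) bound through oxygen to a eugenol unit, C5 carries an allyl group and C7 a methoxy group. C2 and C3 are adjacent stereocentres with their substituents trans, (2S,3R). C2 is benzylic, bound to O1 and para to a phenolic oxygen, so the C2–O1 bond can ionise under acid or hot base. The two allylbenzene units are fragile: they move into conjugation with strong base or metal hydrides and are attacked by electrophilic oxidants. The free phenol is easily oxidised. The difficulty is therefore the absolute and relative configuration at C2/C3 in a labile ring, reached without exposing an alkene to an oxidant.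

The plan exploits the chain O1–C2(aryl)–C3(C9)–C3a. It is a flavanone whose carbonyl carbon has been pushed out of the ring: C9 corresponds to C4 of a chroman-4-one and C3a to C4a. A 1,2-shift of ring A from C4 to C3 therefore turns a flavanone with one stereocentre (C2) into the dihydrobenzofuran with C9 at the ester level.

The descriptors were traced through the sequence and are consistent: (2S)-8 gives (2S,3S)-10, then (2S,3R)-11 and 16. The change from 3S to 3R is a change of substituent priority only. No structure needed correction.

## Logic of the disconnections

**16 to 15.** No skeletal bond is cut. The free O–H on the C2 aryl ring of 16 is traced to an O–S bond of a methanesulfonate in 15. This oxygen must be electron-poor and non-nucleophilic in every earlier step. Nothing is gained in size, but 16 becomes the product of one deprotection. The forward step must break the S–O bond without moving a double bond and without ionising C2–O1.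

**15 to 13 and 14.** The C5–CH2 bond of the ring A allyl group is cut, giving aryl bromide 13 and the three-carbon boron reagent 14. An allyl group cannot pass through the oxidative key step, whereas bromine can and marks C5 unambiguously. The forward coupling must leave the sulfonate C–O bond alone and must not isomerise either allyl group.

**13 to 11 and 12.** The C9–O(aryl) ether bond is cut, giving primary alcohol 11 and the intact commercial phenol 12. Half of the carbon atoms leave in one cut, and what remains is the core with a one-carbon arm. The forward step is a dehydrative etherification at a primary carbon next to C3, under neutral conditions, with 12 as the only free phenol.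

**11 to 10.** No bond is cut. C9 is raised to the ester level, because a carboxylate on C3 is what the ring contraction delivers. The forward reduction must spare the aryl bromide and the aryl sulfonate and must not epimerise C3.

**10 to 8 (through 9).** The C3–C3a bond is cut and C3a is reconnected to C9, which expands the dihydrofuran to a pyranone and makes C9 the ketone carbon C4. Two adjacent stereocentres become one, and 8 belongs to a class with reliable catalytic asymmetric access. The forward step must move ring A and not the C2 aryl group, must relay the C2 configuration to C3 as trans, and must not racemise C2.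

**8 to 4 and 7.** The C2–C1' bond is cut, giving the achiral chromone 4 and the arylboronic acid 7. This is the only place where absolute configuration is created, and a catalytic enantioselective conjugate addition does it in one step. The forward step needs high face selectivity, tolerance of the aryl bromide and sulfonate, and conditions that do not reopen the pyranone.

**7 to 6 to 5.** The B–O bonds to the diol and the O–S bond are cut, leading to commercial 5. The sulfonate is installed on the easily purified diol ester, and the free acid is liberated because it is the competent partner in the conjugate addition.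

**4 to 2 to 1 (through 3).** O1–C2 and C2–C3 are cut, with C2 supplied as a one-carbon electrophile. The C–Br bond is then cut to reach commercial 1. The forward bromination must go para to the hydroxyl group, which the blocked ortho positions and the meta-directing acetyl group ensure.

## Other disconnections considered

**Alternative 1:** The cuts are C2–C1' and C3–C3a in an open chain, with O1–C2 closed later.

- **Forward key step.** The aryllithium A4 would add to the (E)-alkenylboronate A2, which should be available from 12 by propargylation and hydroboration. The resulting ate complex, the ring A iodide A3, Pd(OAc)2, a MandyPhos ligand and a triflate salt would give boronic ester A1. The mechanism is a palladium-induced 1,2-metallate shift: the guaiacyl group goes to the boron-bearing carbon and ring A to its neighbour, anti across the alkene. Oxidation of the C–B bond with retention would give alcohol A5, and acetal removal and closure of O1–C2 would follow.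
- **In favour.** It is convergent. Two C–C bonds and both stereocentres arise in one catalytic operation. Both allyl groups and the eugenyl ether are present from the start, so no bromide placeholder, no late cross-coupling and no stoichiometric oxidant are needed. On step economy it is the better plan: about five or six operations in the longest line against eight.
- **Against.** β-Substituted alkenylboronates are the least reactive class in this coupling. The alkylpalladium intermediate carries a β-aryloxy group and β-hydrogens that can be eliminated. A3 is hindered by its ortho acetal. Two terminal alkenes are exposed to arylpalladium species. The key step closes no ring.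
- **Stereochemical point.** A1 is the anti adduct of the E isomer and has boron where O1 stands in the target. Oxidation with retention followed by an invertive closure would therefore lead to the cis ring. The trans ring would need the Z isomer of A2, or an ionising, thermodynamically controlled closure through the para-alkoxybenzyl cation, which makes the catalyst-set C2 redundant.
- **Comparison.** Both plans rest on a 1,2-aryl shift and both set one centre by catalyst and the other by relay; on that count they are equal. The chosen plan forms the ring, the C3–C3a bond and the trans relation in one step, on a substrate class where that transformation is established.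

**Alternative 2:** C3–C9 is formed first, together with a temporary C2–C9 bond that is cleaved later.

- **Forward key step.** The carbene from ethyl diazoacetate A8 on CuOTf (monovalent copper) with a tert-butyl bis(oxazoline) ligand would add to the furan double bond of benzofuran A7 to give the exo cyclopropane A6. Lewis-acid opening at C2 by an oxygenated arene nucleophile, with inversion, would give the trans ester A9.
- **In favour.** Copper–bis(oxazoline) cyclopropanation of furans and benzofurans is an established enantioselective reaction. The catalyst sets C3 directly. Invertive opening of the cis-fused cyclopropane enforces the trans relation, so the stereochemical relay is as clean as in the chosen plan. The bromide has the same role in both plans.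
- **Against.** After C2–C9 cleavage, C9 still carries the ester carbon, so the arm on C3 of A9 is one carbon too long. The carboxyl carbon must be removed and replaced by oxygen (saponification, decarboxylative oxygenation) before the eugenyl ether can be made. The oxocarbenium ion formed on opening can lose the C3 proton and aromatise the furan ring, erasing both stereocentres. The arene nucleophile can react para to either oxygen. The aromatic C2=C3 bond of A7 is a sluggish carbene acceptor.
- **Comparison.** The diazo ester makes it the less safe plan. The step count is equal at best, and the sequence after the key step is longer and less certain.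

**Alternative 3:** The cuts are C3a–C7a, C6–C7 and C7–O, so ring A is built from a furan.

- **Forward key step.** AuCl3 or Ph3PAuNTf2 would activate the terminal alkynyl ether of A11. The furan attacks, its oxygen is relocated, and the phenol A10 results with both the benzene ring and the dihydrofuran closed. Methylation at the C7 oxygen and acetal removal would finish.
- **In favour.** Two rings form in one isomerisation with complete atom economy and no stoichiometric reagent; on these counts it is better than the chosen plan. The C7 oxygen emerges as the only free phenol, so its methylation is unambiguous. All alkenes and the eugenyl ether are in place, so no late coupling is needed.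
- **Against.** The key step creates no stereocentre, so both centres of A11 need separate enantio- and diastereoselective chemistry beforehand. A11 is an alkynyl ether of a secondary benzylic alcohol, a class prone to [3,3]-sigmatropic shift and to hydration, and it needs strong base to make. The 2,4-disubstituted furan is not a commodity. The terminal alkenes may compete for the activated alkyne. The effort goes into building a guaiacol-type ring that is available ready-made.
- **Comparison.** The chosen plan is weaker on ring count and atom economy of the key step, and stronger on stereocontrol, substrate availability and overall step count.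

Key step: step 6

Assumption: the Pd(OCOCF3)2/t-BuPyOx catalyst is taken to attack the chromone on the same enone face as it attacks 3-methylcyclohex-2-enone, so the (R)-ligand should lead to the (2S)-flavanone. If the sense is the opposite, the (S)-ligand is used and nothing else changes.

## Route

Step 1
Reactants: 1 1-(2-hydroxy-3-methoxyphenyl)ethanone
Product: 2 1-(5-bromo-2-hydroxy-3-methoxyphenyl)ethanone
Conditions: N-bromosuccinimide (1.05 equiv), MeCN, 0 °C to rt
Reagents that add atoms: N-bromosuccinimide, O=C1CCC(=O)N1Br
Why: Electrophilic aromatic bromination; the hydroxyl group directs to its para position C5, which is also meta to the acetyl group, and both ortho positions are occupied. N-Bromosuccinimide avoids handling elemental bromine.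

Step 2
Reactants: 2 1-(5-bromo-2-hydroxy-3-methoxyphenyl)ethanone
Product: 4 6-bromo-8-methoxy-4H-chromen-4-one, via enaminone 3 (not isolated)
Conditions: Me2NCH(OMe)2, toluene, 100 °C; concentrate; then conc. HCl, CH2Cl2, 40 °C
Reagents that add atoms: N,N-dimethylformamide dimethyl acetal, COC(OC)N(C)C
Why: Condensation of the methyl ketone with the formamide acetal gives the vinylogous amide 3. Under acid the phenol adds to its β-carbon and dimethylamine is eliminated (the enaminone route to chromones), so the acetal carbon becomes C2.

Step 3
Reactants: 5 2-methoxy-4-(4,4,5,5-tetramethyl-1,3,2-dioxaborolan-2-yl)phenol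
Product: 6 2-methoxy-4-(4,4,5,5-tetramethyl-1,3,2-dioxaborolan-2-yl)phenyl methanesulfonate
Conditions: MsCl, Et3N, CH2Cl2, 0 °C
Reagents that add atoms: methanesulfonyl chloride, CS(=O)(=O)Cl
Why: O-Sulfonylation of the phenol; the pinacol boronate is inert to MsCl and amine base. The mesylate is electron-withdrawing, should survive acid, oxidant, hydride and palladium catalysis, and can be removed at the end.

Step 4
Reactants: 6 2-methoxy-4-(4,4,5,5-tetramethyl-1,3,2-dioxaborolan-2-yl)phenyl methanesulfonate
Product: 7 [3-methoxy-4-(methylsulfonyloxy)phenyl]boronic acid
Conditions: NaIO4, NH4OAc, acetone/H2O, rt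
Reagents that add atoms: water, O
Why: Hydrolysis of the boronic ester is pulled to the free acid by periodate glycol cleavage of the released pinacol. The free acid is preferred because it should transmetalate to cationic divalent palladium far more readily than the pinacol ester.

Step 5
Reactants: 4 6-bromo-8-methoxy-4H-chromen-4-one; 7 [3-methoxy-4-(methylsulfonyloxy)phenyl]boronic acid (1.5 to 2 equiv)
Product: 8 (2S)-6-bromo-8-methoxy-2-[3-methoxy-4-(methylsulfonyloxy)phenyl]-2,3-dihydro-4H-chromen-4-one
Conditions: Pd(OCOCF3)2 (5 mol %), (R)-t-BuPyOx (6 mol %), NH4PF6 (30 mol %), H2O (5 equiv), ClCH2CH2Cl, 60 °C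
Reagents that add atoms: none
Why: Enantioselective conjugate addition of an arylboronic acid to a chromone under palladium/pyridine–oxazoline catalysis: the cationic arylpalladium species inserts the C2=C3 bond on the enone face left open by the tert-butyl group, and water protonates the palladium enolate. C2 is set as S under catalyst control; no zerovalent palladium takes part, so the aryl bromide and the aryl mesylate are spectators.

Step 6
Reactants: 8 (2S)-6-bromo-8-methoxy-2-[3-methoxy-4-(methylsulfonyloxy)phenyl]-2,3-dihydro-4H-chromen-4-one
Product: 10 methyl (2S,3S)-5-bromo-7-methoxy-2-[3-methoxy-4-(methylsulfonyloxy)phenyl]-2,3-dihydro-1-benzofuran-3-carboxylate (trans), via methyl enol ether 9 (not isolated)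
Conditions: PhI(OAc)2 (1.3 equiv), conc. H2SO4 (0.5 equiv), HC(OMe)3, 0 °C to rt, short reaction time
Reagents that add atoms: trimethyl orthoformate, COC(OC)OC
Why: Acid and the orthoformate convert 8 into the methyl enol ether 9, whose C3 attacks the trivalent iodine of PhI(OAc)2 on the face away from the equatorial C2 aryl group, while methanol caps C4 as the dimethyl ketal. In the half-chair of this trans 3-iodanyl ketal the equatorial C3–I bond is antiperiplanar to the C4–C4a ring bond, so the ipso carbon C4a of ring A moves from C4 to C3 through a bridged phenonium ion as iodobenzene leaves, and the resulting dimethoxycarbenium ion loses a methyl group to acetate to give the ester. The closest known reaction type is the oxidative 1,2-aryl shift of aryl ketones and flavanones with PhI(OAc)2 or Tl(NO3)3 in trimethyl orthoformate, which gives arylacetates and trans 2-aryl-2,3-dihydrobenzofuran-3-carboxylates. The five-membered ring is closed by contraction and not by a new carbon–heteroatom bond: a 3-exo-tet attack of C4a on C3 forms the spiro phenonium ion and cleavage of C4–C4a leaves the dihydrofuran, with C3–C3a as the one new skeletal bond. The new stereocentre C3 is set by substrate control from C2: anti delivery of iodine followed by inversion at C3 during the shift places the ester carbon trans to the aryl group, which is also the more stable arrangement. The step needs migration of ring A in preference to migration of the C2 aryl group (isoflavone path), to loss of the C2 proton (flavone path) and to methanolysis at C3. The ring oxygen O1 ortho to C4a activates the migrating carbon, the mesylate makes the C2 aryl group a poor migrating group and a poor partner for the iodane, and the equatorial aryl group cannot align with the leaving group. Bromine tolerates the oxidant where an allyl group would not, and brief acid contact at or below room temperature limits opening of the pyranone to the chalcone, which would erode the C2 configuration.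

Step 7
Reactants: 10 methyl (2S,3S)-5-bromo-7-methoxy-2-[3-methoxy-4-(methylsulfonyloxy)phenyl]-2,3-dihydro-1-benzofuran-3-carboxylate
Product: 11 4-[(2S,3R)-5-bromo-3-(hydroxymethyl)-7-methoxy-2,3-dihydro-1-benzofuran-2-yl]-2-methoxyphenyl methanesulfonate
Conditions: i-Bu2AlH (3 equiv), CH2Cl2, −78 to 0 °C; aq. potassium sodium tartrate
Reagents that add atoms: none
Why: Reduction of the ester to the primary alcohol by a Lewis-acidic, non-basic aluminium hydride at low temperature, so that neither epimerisation at C3 nor β-elimination of the ring oxygen should occur; aryl bromide and aryl mesylate are inert. The descriptor at C3 changes from S to R by priority only.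

Step 8
Reactants: 11 4-[(2S,3R)-5-bromo-3-(hydroxymethyl)-7-methoxy-2,3-dihydro-1-benzofuran-2-yl]-2-methoxyphenyl methanesulfonate; 12 eugenol (4-allyl-2-methoxyphenol, 1.3 equiv)
Product: 13 4-[(2S,3R)-3-[(4-allyl-2-methoxyphenoxy)methyl]-5-bromo-7-methoxy-2,3-dihydro-1-benzofuran-2-yl]-2-methoxyphenyl methanesulfonate
Conditions: PPh3, diisopropyl azodicarboxylate, THF, 0 °C to rt
Reagents that add atoms: none
Why: Mitsunobu etherification: the primary alcohol is activated as its alkoxyphosphonium ion and displaced by the phenoxide of 12 (pKa about 10) at an achiral CH2 group, so no stereocentre is touched. The substrate phenol is masked as its mesylate and cannot compete.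

Step 9
Reactants: 13 4-[(2S,3R)-3-[(4-allyl-2-methoxyphenoxy)methyl]-5-bromo-7-methoxy-2,3-dihydro-1-benzofuran-2-yl]-2-methoxyphenyl methanesulfonate; 14 2-allyl-4,4,5,5-tetramethyl-1,3,2-dioxaborolane (2 equiv)
Product: 15 4-[(2S,3R)-5-allyl-3-[(4-allyl-2-methoxyphenoxy)methyl]-7-methoxy-2,3-dihydro-1-benzofuran-2-yl]-2-methoxyphenyl methanesulfonate
Conditions: Pd(PPh3)4 (5 mol %), CsF (4 equiv), THF, 65 °C
Reagents that add atoms: none
Why: Suzuki–Miyaura coupling of an aryl bromide with an allylboronate under fluoride activation; Pd(PPh3)4 should insert into the C–Br bond but not into the aryl C–O bond of the mesylate. The anhydrous, weakly basic fluoride conditions disfavour migration of the allyl double bonds, and the boron reagent replaces a toxic allylstannane.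

Step 10
Reactants: 15 4-[(2S,3R)-5-allyl-3-[(4-allyl-2-methoxyphenoxy)methyl]-7-methoxy-2,3-dihydro-1-benzofuran-2-yl]-2-methoxyphenyl methanesulfonate
Product: 16 4-[(2S,3R)-5-allyl-3-[(4-allyl-2-methoxyphenoxy)methyl]-7-methoxy-2,3-dihydro-1-benzofuran-2-yl]-2-methoxyphenol (CNP0138854.1)
Conditions: LiN(i-Pr)2 (3 equiv), THF, −78 to 0 °C; then dilute aq. HCl
Reagents that add atoms: none
Why: Cleavage of the aryl mesylate by E1cB: the amide base removes a proton from the S-methyl group, by far the most acidic site, and the phenoxide is expelled together with sulfene, which the amine takes up. The cold, brief, non-nucleophilic conditions should leave both allyl groups, the aryl ethers and both stereocentres alone.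

## Compound list

1 | 1-(2-hydroxy-3-methoxyphenyl)ethanone | CC(=O)c1cccc(OC)c1O | starting material
2 | 1-(5-bromo-2-hydroxy-3-methoxyphenyl)ethanone | CC(=O)c1cc(Br)cc(OC)c1O | intermediate
3 | (E)-1-(5-bromo-2-hydroxy-3-methoxyphenyl)-3-(dimethylamino)prop-2-en-1-one | CN(C)/C=C/C(=O)c1cc(Br)cc(OC)c1O | intermediate
4 | 6-bromo-8-methoxy-4H-chromen-4-one | O=c1ccoc2c(OC)cc(Br)cc12 | intermediate
5 | 2-methoxy-4-(4,4,5,5-tetramethyl-1,3,2-dioxaborolan-2-yl)phenol | COc1cc(B2OC(C)(C)C(C)(C)O2)ccc1O | starting material
6 | 2-methoxy-4-(4,4,5,5-tetramethyl-1,3,2-dioxaborolan-2-yl)phenyl methanesulfonate | COc1cc(B2OC(C)(C)C(C)(C)O2)ccc1OS(C)(=O)=O | intermediate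
7 | [3-methoxy-4-(methylsulfonyloxy)phenyl]boronic acid | COc1cc(B(O)O)ccc1OS(C)(=O)=O | intermediate
8 | (2S)-6-bromo-8-methoxy-2-[3-methoxy-4-(methylsulfonyloxy)phenyl]-2,3-dihydro-4H-chromen-4-one | O=C1C[C@@H](c2ccc(OS(C)(=O)=O)c(OC)c2)Oc2c(OC)cc(Br)cc12 | intermediate
9 | (2S)-6-bromo-4,8-dimethoxy-2-[3-methoxy-4-(methylsulfonyloxy)phenyl]-2H-chromene | COC1=C[C@@H](c2ccc(OS(C)(=O)=O)c(OC)c2)Oc2c(OC)cc(Br)cc12 | intermediate
10 | methyl (2S,3S)-5-bromo-7-methoxy-2-[3-methoxy-4-(methylsulfonyloxy)phenyl]-2,3-dihydro-1-benzofuran-3-carboxylate (trans) | COC(=O)[C@H]1c2cc(Br)cc(OC)c2O[C@@H]1c1ccc(OS(C)(=O)=O)c(OC)c1 | intermediate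
11 | 4-[(2S,3R)-5-bromo-3-(hydroxymethyl)-7-methoxy-2,3-dihydro-1-benzofuran-2-yl]-2-methoxyphenyl methanesulfonate | OC[C@H]1c2cc(Br)cc(OC)c2O[C@@H]1c1ccc(OS(C)(=O)=O)c(OC)c1 | intermediate
12 | eugenol (4-allyl-2-methoxyphenol) | C=CCc1ccc(O)c(OC)c1 | starting material
13 | 4-[(2S,3R)-3-[(4-allyl-2-methoxyphenoxy)methyl]-5-bromo-7-methoxy-2,3-dihydro-1-benzofuran-2-yl]-2-methoxyphenyl methanesulfonate | C=CCc1ccc(OC[C@H]2c3cc(Br)cc(OC)c3O[C@@H]2c2ccc(OS(C)(=O)=O)c(OC)c2)c(OC)c1 | intermediate
14 | 2-allyl-4,4,5,5-tetramethyl-1,3,2-dioxaborolane | C=CCB1OC(C)(C)C(C)(C)O1 | starting material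
15 | 4-[(2S,3R)-5-allyl-3-[(4-allyl-2-methoxyphenoxy)methyl]-7-methoxy-2,3-dihydro-1-benzofuran-2-yl]-2-methoxyphenyl methanesulfonate | C=CCc1ccc(OC[C@H]2c3cc(CC=C)cc(OC)c3O[C@@H]2c2ccc(OS(C)(=O)=O)c(OC)c2)c(OC)c1 | intermediate
16 | 4-[(2S,3R)-5-allyl-3-[(4-allyl-2-methoxyphenoxy)methyl]-7-methoxy-2,3-dihydro-1-benzofuran-2-yl]-2-methoxyphenol | C=CCc1ccc(OC[C@H]2c3cc(CC=C)cc(OC)c3O[C@@H]2c2ccc(O)c(OC)c2)c(OC)c1 | target

## Step count and least certain steps

Total step count: 10. Longest linear sequence: 8 steps (1, 2, 4, 8, 10, 11, 13, 15, 16). The branch 5, 6, 7 joins at step 5 and is equally long.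

**Step 6 (key step).** The most likely failure is stalling of the aryl shift, because the migrating carbon C4a has bromine and methoxy in its meta positions. Loss of the C2 proton towards the flavone, methanol substitution at C3, or slow acid-promoted opening of the pyranone (with erosion of the C2 configuration) could then take over.

Fallback: a Wolff ring contraction, which does not depend on the electron density of ring A. It sets out from 8 and returns at 10.
- 8 is deprotonated with LiN(SiMe3)2 at −78 °C and acylated with 2,2,2-trifluoroethyl trifluoroacetate to the 3-(trifluoroacetyl) ketone F1.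
- 4-Acetamidobenzenesulfonyl azide and Et3N in MeCN convert F1 into the 3-diazo ketone F2 by detrifluoroacetylative diazo transfer.
- Irradiation of F2 in methanol expels dinitrogen and moves ring A from C4 to C3, giving the ketene F3. Methanol adds to F3 to give 10 together with its cis C3 epimer F4.
- NaOMe in MeOH equilibrates F4 to trans 10.

The enolate must be kept cold to avoid β-elimination of the ring oxygen. The azide and the diazo ketone are handled on small scale behind a shield.

**Step 5.** The likely failures are slow insertion with competing protodeboronation of the electron-poor boronic acid, or insufficient face selectivity on this 8-methoxy chromone. The sense of induction also rests on the stated assumption.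

Fallback: racemic synthesis and kinetic resolution. It sets out from 2 and returns at 8.
- Amine-catalysed aldol condensation of 2 with 4-formyl-2-methoxyphenyl methanesulfonate (O=Cc1ccc(OS(C)(=O)=O)c(OC)c1; pyrrolidine, EtOH, 60 °C) gives the 2'-hydroxychalcone F5.
- Heating F5 with NaOAc closes it by oxa-Michael addition to racemic flavanone, that is 8 together with its (2R) enantiomer F6.
- Transfer hydrogenation with RuCl(p-cymene)(TsDPEN) and HCO2H/Et3N is run to about half conversion, using the catalyst enantiomer that reduces the (2R) ketone faster. It converts F6 into the cis flavan-4-ol F7, which is separated, and leaves 8.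

**Step 9.** The likely failures are migration of an allyl double bond into conjugation through palladium hydride species, or Heck-type addition of the arylpalladium intermediate to a terminal alkene. Oxidative addition to this electron-rich bromide is slow, which gives these paths time.

Fallback: reversed polarity. It sets out from 13 and returns at 15.
- Miyaura borylation of 13 (bis(pinacolato)diboron, PdCl2(dppf), KOAc, dioxane, 80 °C) gives the arylboronate F8.
- Coupling of F8 with allyl bromide (Pd(PPh3)4, K2CO3, THF/H2O, rt to 50 °C) proceeds through a π-allylpalladium species and gives 15.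

**Step 10.** The likely failure is competing deprotonation of a benzylic–allylic CH2 group by the amide base, which would move a double bond into conjugation. Recapture of sulfene by the phenoxide is a second possibility.

Fallback: exchange of the protecting group before any alkene is present. It sets out from 11 and returns at 16.
- The mesylate of 11 is hydrolysed (KOH, MeOH/H2O, 60 °C) to the phenol alcohol F9.
- The phenoxide of F9 is acetylated selectively (Ac2O, aq. NaOH, THF, 0 °C) to the aryl acetate F10.
- Mitsunobu reaction of F10 with 12 gives the ether F11.
- Coupling of F11 with 14 under the conditions of step 9 gives the diallyl acetate F12.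
- K2CO3 in MeOH at rt removes the acetate from F12 and gives 16.

## Further compounds

F1 | step 6 | (2S)-6-bromo-8-methoxy-2-[3-methoxy-4-(methylsulfonyloxy)phenyl]-3-(trifluoroacetyl)-2,3-dihydro-4H-chromen-4-one (C3 unassigned, largely enolised) | O=C1C(C(=O)C(F)(F)F)[C@@H](c2ccc(OS(C)(=O)=O)c(OC)c2)Oc2c(OC)cc(Br)cc12
F2 | step 6 | 6-bromo-3-diazo-8-methoxy-2-[3-methoxy-4-(methylsulfonyloxy)phenyl]-2,3-dihydro-4H-chromen-4-one, C2 arranged as in 8 (descriptor 2R by priority) | O=C1C(=[N+]=[N-])[C@@H](c2ccc(OS(C)(=O)=O)c(OC)c2)Oc2c(OC)cc(Br)cc12
F3 | step 6 | ketene of the ring-contracted acid, 5-bromo-7-methoxy-2-[3-methoxy-4-(methylsulfonyloxy)phenyl]-1-benzofuran-3(2H)-ylidene ketene, C2 arranged as in 10 | O=C=C1c2cc(Br)cc(OC)c2O[C@@H]1c1ccc(OS(C)(=O)=O)c(OC)c1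
F4 | step 6 | methyl (2S,3R)-5-bromo-7-methoxy-2-[3-methoxy-4-(methylsulfonyloxy)phenyl]-2,3-dihydro-1-benzofuran-3-carboxylate (cis) | COC(=O)[C@@H]1c2cc(Br)cc(OC)c2O[C@@H]1c1ccc(OS(C)(=O)=O)c(OC)c1
F5 | step 5 | (E)-1-(5-bromo-2-hydroxy-3-methoxyphenyl)-3-[3-methoxy-4-(methylsulfonyloxy)phenyl]prop-2-en-1-one | O=C(/C=C/c1ccc(OS(C)(=O)=O)c(OC)c1)c1cc(Br)cc(OC)c1O
F6 | step 5 | (2R)-6-bromo-8-methoxy-2-[3-methoxy-4-(methylsulfonyloxy)phenyl]-2,3-dihydro-4H-chromen-4-one | O=C1C[C@H](c2ccc(OS(C)(=O)=O)c(OC)c2)Oc2c(OC)cc(Br)cc12
F7 | step 5 | 4-[(2R,4R)-6-bromo-4-hydroxy-8-methoxy-3,4-dihydro-2H-chromen-2-yl]-2-methoxyphenyl methanesulfonate (cis) | O[C@@H]1C[C@H](c2ccc(OS(C)(=O)=O)c(OC)c2)Oc2c(OC)cc(Br)cc12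
F8 | step 9 | 4-[(2S,3R)-3-[(4-allyl-2-methoxyphenoxy)methyl]-7-methoxy-5-(4,4,5,5-tetramethyl-1,3,2-dioxaborolan-2-yl)-2,3-dihydro-1-benzofuran-2-yl]-2-methoxyphenyl methanesulfonate | C=CCc1ccc(OC[C@H]2c3cc(B4OC(C)(C)C(C)(C)O4)cc(OC)c3O[C@@H]2c2ccc(OS(C)(=O)=O)c(OC)c2)c(OC)c1
F9 | step 10 | 4-[(2S,3R)-5-bromo-3-(hydroxymethyl)-7-methoxy-2,3-dihydro-1-benzofuran-2-yl]-2-methoxyphenol | OC[C@H]1c2cc(Br)cc(OC)c2O[C@@H]1c1ccc(O)c(OC)c1
F10 | step 10 | 4-[(2S,3R)-5-bromo-3-(hydroxymethyl)-7-methoxy-2,3-dihydro-1-benzofuran-2-yl]-2-methoxyphenyl acetate | OC[C@H]1c2cc(Br)cc(OC)c2O[C@@H]1c1ccc(OC(C)=O)c(OC)c1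
F11 | step 10 | 4-[(2S,3R)-3-[(4-allyl-2-methoxyphenoxy)methyl]-5-bromo-7-methoxy-2,3-dihydro-1-benzofuran-2-yl]-2-methoxyphenyl acetate | C=CCc1ccc(OC[C@H]2c3cc(Br)cc(OC)c3O[C@@H]2c2ccc(OC(C)=O)c(OC)c2)c(OC)c1
F12 | step 10 | 4-[(2S,3R)-5-allyl-3-[(4-allyl-2-methoxyphenoxy)methyl]-7-methoxy-2,3-dihydro-1-benzofuran-2-yl]-2-methoxyphenyl acetate | C=CCc1ccc(OC[C@H]2c3cc(CC=C)cc(OC)c3O[C@@H]2c2ccc(OC(C)=O)c(OC)c2)c(OC)c1
A1 | alternative 1 | pinacol 1,2-diaryl-3-(4-allyl-2-methoxyphenoxy)propylboronate, anti adduct carrying the acetal-protected guaiacyl group on the boron-bearing carbon and ring A on the next carbon | C=CCc1ccc(OC[C@H]([C@H](B2OC(C)(C)C(C)(C)O2)c2ccc(OCOC)c(OC)c2)c2cc(CC=C)cc(OC)c2OCOC)c(OC)c1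
A2 | alternative 1 | (E)-2-[3-(4-allyl-2-methoxyphenoxy)prop-1-en-1-yl]-4,4,5,5-tetramethyl-1,3,2-dioxaborolane | C=CCc1ccc(OC/C=C/B2OC(C)(C)C(C)(C)O2)c(OC)c1
A3 | alternative 1 | 5-allyl-1-iodo-3-methoxy-2-(methoxymethoxy)benzene | C=CCc1cc(I)c(OCOC)c(OC)c1
A4 | alternative 1 | [3-methoxy-4-(methoxymethoxy)phenyl]lithium | [Li]c1ccc(OCOC)c(OC)c1
A5 | alternative 1 | secondary benzylic alcohol from oxidation of A1 with retention | C=CCc1ccc(OC[C@H]([C@H](O)c2ccc(OCOC)c(OC)c2)c2cc(CC=C)cc(OC)c2OCOC)c(OC)c1
A6 | alternative 2 | exo ethyl 5-bromo-7-methoxy-1a,6b-dihydro-1H-cyclopropa[b]benzofuran-1-carboxylate | CCOC(=O)[C@@H]1[C@H]2c3cc(Br)cc(OC)c3O[C@@H]12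
A7 | alternative 2 | 5-bromo-7-methoxy-1-benzofuran | COc1cc(Br)cc2ccoc12
A8 | alternative 2 | ethyl diazoacetate | CCOC(=O)C=[N+]=[N-]
A9 | alternative 2 | ethyl 2-[(2S,3S)-5-bromo-2-(4-hydroxy-3-methoxyphenyl)-7-methoxy-2,3-dihydro-1-benzofuran-3-yl]acetate (trans) | CCOC(=O)C[C@H]1c2cc(Br)cc(OC)c2O[C@@H]1c1ccc(O)c(OC)c1
A10 | alternative 3 | 7-hydroxy analogue of the target with the guaiacyl oxygen as methoxymethyl ether | C=CCc1ccc(OC[C@H]2c3cc(CC=C)cc(O)c3O[C@@H]2c2ccc(OCOC)c(OC)c2)c(OC)c1
A11 | alternative 3 | ethynyl ether of 3-(4-allyl-2-methoxyphenoxy)-2-(4-allylfuran-2-yl)-1-[3-methoxy-4-(methoxymethoxy)phenyl]propan-1-ol, configured as in A10 | C=CCc1ccc(OC[C@@H](c2cc(CC=C)co2)[C@H](OC#C)c2ccc(OCOC)c(OC)c2)c(OC)c1
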